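**Numbering.** Ring A (five-membered): C1 (quaternary, CH3)–C2–C3–C4 (OH, isopropyl)–C5 (H). Ring B (seven-membered): C5–C6 (OAr)–C7 (=O)–C8 (OH, CH3)–C9 (OH)–C10–C1. Bicyclic compounds are named as bicyclo[5.3.0]decanes with these locants. Compounds are numbered 1–29 in the order of their first appearance in the steps; the list follows the steps.

## Analysis of the target

Compound 29 is a daucane-type sesquiterpenoid ester: a cyclopentane (ring A, C1–C5) trans-fused along C1–C5 to a cycloheptanone (ring B), with the C6 oxygen acylated by 4-hydroxybenzoic acid. It has six stereocentres: C1 (R, quaternary, methyl), C4 (R, tertiary carbinol with isopropyl), C5 (S), C6 (R), C8 (S, tertiary carbinol with methyl) and C9 (S). The C1 methyl and H5 are anti across the ring fusion and the C4 hydroxyl lies on the face of the C1 methyl. The C6 acyloxy group and the cis-related C8 and C9 hydroxyls lie on the opposite face, that of H5. The sensitive region is the C7 ketone: C6 is epimerisable and open to acyl migration, the C8/C9 α,β-dihydroxy unit is open to retro-aldol cleavage and α-ketol shift, the tertiary C4 alcohol can dehydrate or add to C7, and the phenol is free. The difficulty is density: seven of the ten ring carbons carry a substituent or a stereocentre, the quaternary C1 sits at a trans ring fusion, and ring B must be closed with four different oxidation levels (C6 to C9) in place. The strategy rests on the fact that C4, C5 and C1 of ring A are the carbonyl, α and β carbons of a cyclopent-2-enone, so the C1 methyl and the oxygenated C6 can be attached to C1 and C5 in one operation while the C4 carbonyl remains for the isopropyl group.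

## Retrosynthetic reasoning

**29 ⇒ 28.** The last bond cut is the benzyl–oxygen bond of a protected phenol. Hydrogenolysis is neutral, so the C6–C9 array, which is prone to migration and retro-aldol cleavage, meets neither acid nor base at the end.

**28 ⇒ 27.** The C8–O and C9–O bonds are cut together, back to the C8=C9 enone 27. The two hydroxyls are cis and on the H5 face, which is what a syn-dihydroxylation from the face opposite the axial C1 methyl should give. The cut is placed after the esterification so that the secondary C9 hydroxyl never competes with C6–OH for the acyl group.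

**27 ⇒ 25 + 26.** The ester C–O bond at C6 is cut to the diol enone 25 and the acid chloride 26. In 25 the only other hydroxyl is the hindered tertiary one at C4, so no further protection is needed. Compound 25 comes from the bis-silyl ether 24 by desilylation.

**24 ⇒ 22.** The C8–C9 bond of ring B is cut. C8 is α to the C7 ketone and can be the nucleophile as the enol silane of 22; C9 is at the aldehyde oxidation level and can be the electrophile as its dimethyl acetal. The roles of the two carbons are fixed in advance, which excludes the crossed aldol of C10 onto C7 that would close a five-membered ring. The methoxy group left on C9 in 23 is then eliminated, which gives exactly the C8=C9 enone needed above. The forward reaction has to close a seven-membered ring between two arms that are already trans on ring A.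

**22 ⇒ 21 ⇒ 20 ⇒ 19.** These are adjustments of functional groups. The enol silane 22 comes from the ethyl ketone 21 by kinetic enolisation, and 21 from the dithiane 20. The C4 hydroxyl of 19 is silylated to 20 because it is cis to the C6 arm and γ to C7, and would otherwise close onto the unmasked ketone as a five-membered hemiketal.

**19 ⇒ 17 + 18.** The C4–isopropyl bond is cut to the cyclopentanone 17 and the Grignard reagent 18. The carbonyl carbon of the original enone is the natural acceptor, and the adjacent C5 side chain should direct the nucleophile to the opposite face, which is the configuration of 29. Compound 17 is the silyl ether of the aldol adduct 16.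

**16 ⇒ 7 + 14 + 13.** The C1–CH3 and C5–C6 bonds are cut in one retrosynthetic step. This is the point at which ring A of 29 matches a cyclopent-2-enone without any adjustment. The forward reaction has to create the quaternary C1 under catalyst control, attach C6 at C5 trans to the C10 arm, and set the C6 carbinol. It joins the enone 7, the methyl donor 14 and the aldehyde 13, and fixes three stereocentres and both arms of ring B.

**7 ⇒ 4 ⇒ 1 + 2 and 13 ⇒ 10 ⇒ 8.** The enone 7 comes from the allyl enone 4 by cleavage of the terminal alkene and acetalisation, and 4 from the vinylogous ester 1 and the allyl Grignard reagent 2 by addition and carbonyl transposition. The aldehyde 13 comes from 8 by ethylation to 10 and then formylation at the same carbon. Both fragments are two routine steps from commercial materials, so the risk sits in the three-component step.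

## Alternatives that were turned down

**Alternative 1:** Ring B is cut at C7–C8 and C10–C1. This leads to the diene A2 (6-ethenyl-7-methyl-1,4-dioxaspiro[4.4]non-6-ene) and the vinyldiazo ester A3 (methyl 2-diazobut-3-enoate). In the forward sense a chiral dirhodium tetracarboxylate turns A3 into a vinylcarbene that cyclopropanates the terminal C6=C7 alkene of A2. The cis-divinylcyclopropane then undergoes a Cope rearrangement that joins C10 to C1 and gives the bicyclic diene ester A1.
- For it: ring B and the quaternary C1 arise in one catalytic, enantioselective step from two small fragments, and the C8=C9 alkene needed for the diol is already present. The bicycle is reached in far fewer steps than in the chosen route; on this point the alternative is clearly stronger.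
- Against it for 29: in A1, C7 is a methylene that must be oxidised between two alkenes. The C8 substituent is an ester that must be taken down to a methyl group in about three operations. C5=C6 must be converted into H5 and a C6 oxygen, with the trans fusion set by an external reagent. The sigmatropic step must also bring the fully substituted C1 terminus of A2 into a boat transition state.
- Comparison: A1 has the right ring but the wrong oxidation level at four consecutive carbons (C5 to C8). The chosen strategy closes ring B later, but its fragments deliver the C6 oxygen, the C7 carbonyl and the C8 methyl at their final oxidation levels and fix C5 before the ring exists.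

**Alternative 2:** Both rings are cut at once, at C1–C5 and C9–C10. This leads to the acyclic ene–vinylcyclopropane A5 ((3S,1E)-3-[(tert-butyldimethylsilyl)oxy]-6-methyl-1-[1-(triethylsilyloxy)cyclopropyl]hepta-1,6-diene). A monovalent rhodium catalyst would promote the intramolecular (5+2) cycloaddition of the 1,1-disubstituted alkene with the vinylcyclopropane, opening the three-membered ring and giving the bicyclic silyl enol ether A4.
- For it: the whole bicyclo[5.3.0]decane forms in one step and the quaternary C1 comes from a simple alkene. The C6=C7 enol ether of A4 is a direct handle for the C7 ketone and for oxidation at C6. In ring construction it is more economical than the chosen route.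
- Against it for 29: A4 is cis-fused, whereas 29 has the C1 methyl and H5 anti. C5 is not α to a carbonyl, so its inversion would need a desaturation and reduction sequence. C8 and C9 are bare methylenes, so the C8 methyl must be introduced by an alkylation that has to choose C8 over C6, followed by desaturation. C4 is a secondary silyl ether whose stereocentre only relays chirality before it is oxidised for the isopropyl addition.
- Comparison: the chosen strategy gives up the one-step bicycle, but the trans relation of the two arms is built into the aldol adduct 16 and the C8 methyl is carried from the start.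

**Alternative 3:** Ring A is cut at C4–C5. This leads to the prochiral dienone aldehyde A7 (3-(1-methyl-4-oxocyclohexa-2,5-dien-1-yl)propanal). A chiral triazolium-derived carbene would turn the aldehyde carbon C4 into an acyl anion equivalent that adds to C5 of one of the two enantiotopic enone arms (intramolecular Stetter reaction), giving the bicyclic enedione A6.
- For it: desymmetrisations of this type are dependable in enantiocontrol, probably more so than a copper-catalysed methyl transfer to a cyclopentenone. A7 is short to make, and C1 and C5 are fixed in one organocatalytic step.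
- Against it for 29: A6 has a six-membered ring B that lacks C8, so a regioselective one-carbon ring expansion between C7 and C9 is needed. It is cis-fused, C6 carries no oxygen, and its alkene lies at C9=C10 and not at C8=C9. The C4 and C7 ketones must also be told apart before the isopropyl group can be added.
- Comparison: three corrections of the skeleton (ring size, ring fusion, position of unsaturation) stand against one well-behaved key step. The chosen strategy accepts a less secure enantioselective step and in return never has to change ring size or ring fusion.

Key step: step 5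

Assumption: 29 is addressed as the open hydroxy ketone that is written; a possible equilibrium with the C4–O–C7 hemiketal is a property of the compound itself and is not treated further.

## Route

Step 1
Reactants: 1 3-ethoxycyclopent-2-en-1-one; 2 allylmagnesium bromide
Product: 4 3-allylcyclopent-2-en-1-one, via bromomagnesium alkoxide 3 (not isolated)
Conditions: 2 (1.2 equiv), THF, 0 °C; then 1 M HCl, 0 °C, short contact
Reagents that add atoms: water, O
Why: 1,2-Addition of the Grignard reagent to the vinylogous ester, then acid-induced loss of the tertiary hydroxyl and hydrolysis of the enol ether (Stork–Danheiser transposition), moves the carbonyl to the former C–OEt carbon and leaves the allyl group at the β-position; brief, cold acid keeps the allyl double bond out of conjugation.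

Step 2
Reactants: 4 3-allylcyclopent-2-en-1-one
Product: 7 3-(2,2-dimethoxyethyl)cyclopent-2-en-1-one, via methoxy hydroperoxide 5 (not isolated), via keto aldehyde 6 (not isolated)
Conditions: O3, CH2Cl2/MeOH (4:1), −78 °C, Sudan Red 7B as end-point indicator; Me2S, −78 °C to rt; then HC(OMe)3, p-TsOH·H2O (cat.), rt; NaHCO3
Reagents that add atoms: methanol, CO; trimethyl orthoformate, COC(OC)OC
Why: Ozone is electrophilic and should cleave the isolated terminal alkene well before the electron-poor enone double bond (chemoselective ozonolysis with a dye end point). The sensitive, doubly activated aldehyde 6 is not isolated but acetalised at once under mild acid catalysis, the conjugated ketone reacting much more slowly.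

Step 3
Reactants: 8 1,3-dithiane
Product: 10 2-ethyl-1,3-dithiane, via 2-lithio-1,3-dithiane 9 (not isolated)
Conditions: n-BuLi, THF, −30 °C; EtI, −78 °C to rt
Reagents that add atoms: iodoethane, CCI
Why: Corey–Seebach alkylation: the sulfur-stabilised C2 anion displaces iodide from the primary halide.

Step 4
Reactants: 10 2-ethyl-1,3-dithiane
Product: 13 2-ethyl-1,3-dithiane-2-carbaldehyde, via 2-ethyl-2-lithio-1,3-dithiane 11 (not isolated), via lithium hemiaminal alkoxide 12 (not isolated)
Conditions: n-BuLi, THF, −20 °C; DMF, −78 to 0 °C; aq NH4Cl
Reagents that add atoms: N,N-dimethylformamide, CN(C)C=O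
Why: Second Corey–Seebach metalation followed by formylation with the formamide; the tetrahedral adduct 12 persists until work-up, so the aldehyde is never exposed to the carbanion, and the product has no α-hydrogen.

Step 5
Reactants: 7 3-(2,2-dimethoxyethyl)cyclopent-2-en-1-one; 14 methylmagnesium bromide; 13 2-ethyl-1,3-dithiane-2-carbaldehyde
Product: 16 (2S,3R)-3-(2,2-dimethoxyethyl)-2-[(R)-(2-ethyl-1,3-dithian-2-yl)(hydroxy)methyl]-3-methylcyclopentan-1-one, via magnesium enolate 15 (not isolated)
Conditions: Cu(OTf)2 (5 mol %), (S)-1-(1-hydroxy-4-methylpentan-2-yl)-3-mesityl-4,5-dihydroimidazolium hexafluorophosphate or its antipode (NHC precursor, 7 mol %), 14 (1.2 equiv), Et2O, −30 to 0 °C; then 13 (1.5 equiv), −78 to −40 °C; aq NH4Cl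
Reagents that add atoms: none
Why: The Grignard reagent deprotonates the imidazolinium salt and converts Cu(OTf)2 into a monovalent methylcopper–NHC species, which binds the enone π-bond, adds oxidatively at the β-carbon C1 and reductively eliminates from trivalent copper, forming C1–CH3 and the magnesium enolate 15 with its double bond fixed at C4=C5. The closest known reaction type is the copper/NHC-catalysed asymmetric conjugate addition of Grignard reagents to β-substituted cyclic enones that creates quaternary centres, combined with aldehyde trapping of the magnesium enolate; five-membered enones are the less selective substrates of that class. No ring is closed in this step. C1 is set by the ligand, whose antipode is chosen in a preliminary run so that methyl is delivered to the enone face that gives (R). Aldehyde 13 cannot enolise and has a quaternary α-carbon, so it should react through a closed six-membered chair transition state around magnesium (Zimmerman–Traxler); since the ring enolate can only have C1 trans to OMg, this leads to the anti adduct, which is (R) at C6. C5 is set by the substrate: the bulky aldehyde should approach the enolate face that carries the C1 methyl and avoid the larger 2,2-dimethoxyethyl arm, which gives (S) at C5 and places the two arms of the future ring B trans on ring A. The step therefore needs 1,4- over 1,2-addition (copper), enantioface control (ligand), C5 face control (methyl versus acetal arm) and anti selectivity at C6 (closed transition state with a hindered aldehyde); the slight excess of 13 also consumes residual 14.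

Step 6
Reactants: 16 aldol adduct
Product: 17 (2S,3R)-2-[(R)-[(tert-butyldimethylsilyl)oxy](2-ethyl-1,3-dithian-2-yl)methyl]-3-(2,2-dimethoxyethyl)-3-methylcyclopentan-1-one
Conditions: TBSOTf (1.2 equiv), 2,6-lutidine, CH2Cl2, −78 °C
Reagents that add atoms: tert-butyldimethylsilyl trifluoromethanesulfonate, CC(C)(C)[Si](C)(C)OS(=O)(=O)C(F)(F)F
Why: Silylation of the hindered secondary carbinol with a silyl triflate; the weak base and low temperature avoid retro-aldol cleavage and β-elimination of the β-hydroxy ketone and should leave the dimethyl acetal untouched, since silyl triflates attack acetals only at higher temperature and in excess.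

Step 7
Reactants: 17 silyl ether of the aldol adduct; 18 isopropylmagnesium chloride
Product: 19 (1R,2S,3R)-2-[(R)-[(tert-butyldimethylsilyl)oxy](2-ethyl-1,3-dithian-2-yl)methyl]-3-(2,2-dimethoxyethyl)-3-methyl-1-(propan-2-yl)cyclopentan-1-ol
Conditions: 18 (3 equiv), anhydrous CeCl3 (3 equiv), THF, −78 to −20 °C; aq NH4Cl
Reagents that add atoms: none
Why: Organocerium 1,2-addition: the weakly basic, oxophilic reagent should add to the hindered, enolisable ketone where the Grignard reagent alone would enolise it, reduce it by β-hydride transfer or trigger loss of the β-silyloxy group. The isopropyl group should enter C4 from the face opposite the large C5 side chain, giving the (R) carbinol with the hydroxyl cis to that chain.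

Step 8
Reactants: 19 tertiary alcohol
Product: 20 trimethylsilyl ether of 19 at the C4 hydroxyl, configuration unchanged
Conditions: N-(trimethylsilyl)imidazole, CH2Cl2, rt to 40 °C
Reagents that add atoms: N-(trimethylsilyl)imidazole, C[Si](C)(C)n1ccnc1
Why: Silylation of a tertiary alcohol with a non-acidic silyl donor that does not touch the acetal; the cap prevents the C4 hydroxyl from closing onto the C7 ketone as a five-membered hemiketal once that ketone is unmasked.

Step 9
Reactants: 20 bis-silyl ether dithiane
Product: 21 (1R)-1-[(tert-butyldimethylsilyl)oxy]-1-[(1S,2R,5R)-2-(2,2-dimethoxyethyl)-2-methyl-5-(propan-2-yl)-5-[(trimethylsilyl)oxy]cyclopentyl]butan-2-one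
Conditions: MeI (excess), CaCO3, MeCN/H2O (9:1), 40 °C
Reagents that add atoms: water, O
Why: Alkylative hydrolysis of the dithiane: S-methylation turns sulfur into a leaving group and water adds to the thionium ion. The carbonate buffer keeps the medium near neutral, so the acetal and both silyl ethers should survive and C6 should not epimerise.

Step 10
Reactants: 21 ethyl ketone
Product: 22 trimethylsilyl enol ether of 21 with the double bond at C7=C8 (Z isomer expected to dominate), other centres unchanged
Conditions: LiN(iPr)2, THF, −78 °C; TMSCl, Et3N, −78 to 0 °C; cold NaHCO3, pentane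
Reagents that add atoms: chlorotrimethylsilane, C[Si](C)(C)Cl
Why: Kinetic enolisation and O-silylation: the amide base should remove a proton from the unhindered C8 methylene and not from the C6 methine, which is shielded by the silyloxy group and ring A, so the enol silane is regiodefined. Its geometry is irrelevant because C8 becomes trigonal again.

Step 11
Reactants: 22 enol silane
Product: 24 (1R,4R,5S,6R)-6-[(tert-butyldimethylsilyl)oxy]-1,8-dimethyl-4-(propan-2-yl)-4-[(trimethylsilyl)oxy]bicyclo[5.3.0]dec-8-en-7-one, via β-methoxy ketone 23 (not isolated)
Conditions: TMSOTf (0.2 equiv), 2,6-di-tert-butyl-4-methylpyridine, CH2Cl2 (0.005 M), −78 °C; then DBU, 0 °C to rt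
Reagents that add atoms: none
Why: Intramolecular Mukaiyama aldol-type addition to an acetal: the silyl triflate ionises the acetal to a C9 oxocarbenium ion, which C8 of the enol silane attacks in a 7-(enolendo)-exo-trig closure between the trans-disposed arms, giving the trans-fused ring B. DBU then removes the C8 proton and expels the C9 methoxy group (E1cB) to give the conjugated C8=C9 enone. The C6 silyloxy group is equatorial, the arrangement expected to be favoured should any enolisation toward C6 occur.

Step 12
Reactants: 24 bicyclic enone
Product: 25 (1R,4R,5S,6R)-4,6-dihydroxy-1,8-dimethyl-4-(propan-2-yl)bicyclo[5.3.0]dec-8-en-7-one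
Conditions: HF·pyridine, pyridine, THF, 0 °C to rt
Reagents that add atoms: none
Why: Fluoride-mediated desilylation should cleave both silyl ethers under buffered, weakly acidic conditions that neither enolise the α-hydroxy ketone nor dehydrate the tertiary alcohol.

Step 13
Reactants: 25 diol enone; 26 4-(benzyloxy)benzoyl chloride
Product: 27 (1R,4R,5S,6R)-4-hydroxy-1,8-dimethyl-7-oxo-4-(propan-2-yl)bicyclo[5.3.0]dec-8-en-6-yl 4-(benzyloxy)benzoate
Conditions: 26 (1.3 equiv), Et3N, DMAP (0.1 equiv), CH2Cl2, 0 °C to rt
Reagents that add atoms: none
Why: DMAP-catalysed acylation; only the secondary C6 hydroxyl should react, the tertiary C4 hydroxyl being too hindered, and esterifying before the diol exists removes any competition from C9–OH.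

Step 14
Reactants: 27 ester enone
Product: 28 (1R,4R,5S,6R,8S,9S)-4,8,9-trihydroxy-1,8-dimethyl-7-oxo-4-(propan-2-yl)bicyclo[5.3.0]decan-6-yl 4-(benzyloxy)benzoate
Conditions: OsO4 (5 mol %), NMO (2 equiv), citric acid (1 equiv), t-BuOH/H2O (1:1), rt
Reagents that add atoms: osmium tetroxide, O=[Os](=O)(=O)=O; N-methylmorpholine N-oxide, C[N+]1([O-])CCOCC1; water, O
Why: Catalytic syn-dihydroxylation (Upjohn type, acid-accelerated for the electron-poor alkene) adds both oxygens to one face of C8=C9 through a [3+2] osmate ester. The reagent should approach from the face opposite the axial C1 methyl, the C6 ester being equatorial, which gives 8S,9S with both hydroxyls on the H5 face.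

Step 15
Reactants: 28 benzyl-protected triol ester
Product: 29 (1R,4R,5S,6R,8S,9S)-4,8,9-trihydroxy-1,8-dimethyl-7-oxo-4-(propan-2-yl)bicyclo[5.3.0]decan-6-yl 4-hydroxybenzoate (CNP0241001.1)
Conditions: H2 (1 atm), Pd/C (10 %), EtOAc, rt
Reagents that add atoms: none
Why: Hydrogenolysis of the benzyl aryl ether under neutral conditions frees the phenol without acid or base, so the acyloxy dihydroxy ketone array should not be disturbed.

## Compound list

1 | 3-ethoxycyclopent-2-en-1-one | CCOC1=CC(=O)CC1 | starting material
2 | allylmagnesium bromide | C=CC[Mg]Br | starting material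
3 | bromomagnesium 1-allyl-3-ethoxycyclopent-2-en-1-olate (racemic) | C=CCC1(O[Mg]Br)C=C(OCC)CC1 | intermediate (not isolated)
4 | 3-allylcyclopent-2-en-1-one | C=CCC1=CC(=O)CC1 | intermediate
5 | 3-(2-hydroperoxy-2-methoxyethyl)cyclopent-2-en-1-one (racemic) | COC(OO)CC1=CC(=O)CC1 | intermediate (not isolated)
6 | 2-(3-oxocyclopent-1-en-1-yl)acetaldehyde | O=CCC1=CC(=O)CC1 | intermediate (not isolated)
7 | 3-(2,2-dimethoxyethyl)cyclopent-2-en-1-one | COC(CC1=CC(=O)CC1)OC | intermediate
8 | 1,3-dithiane | C1CSCSC1 | starting material
9 | 2-lithio-1,3-dithiane | [Li]C1SCCCS1 | intermediate (not isolated)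
10 | 2-ethyl-1,3-dithiane | CCC1SCCCS1 | intermediate
11 | 2-ethyl-2-lithio-1,3-dithiane | CCC1([Li])SCCCS1 | intermediate (not isolated)
12 | lithium (dimethylamino)(2-ethyl-1,3-dithian-2-yl)methanolate (racemic) | CCC1(C(O[Li])N(C)C)SCCCS1 | intermediate (not isolated)
13 | 2-ethyl-1,3-dithiane-2-carbaldehyde | CCC1(C=O)SCCCS1 | intermediate
14 | methylmagnesium bromide | C[Mg]Br | starting material
15 | bromomagnesium (3R)-3-(2,2-dimethoxyethyl)-3-methylcyclopent-1-en-1-olate | Br[Mg]OC1=C[C@@](C)(CC(OC)OC)CC1 | intermediate (not isolated)
16 | (2S,3R)-3-(2,2-dimethoxyethyl)-2-[(R)-(2-ethyl-1,3-dithian-2-yl)(hydroxy)methyl]-3-methylcyclopentan-1-one | O=C1CC[C@](C)(CC(OC)OC)[C@H]1[C@@H](O)C2(CC)SCCCS2 | intermediate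
17 | (2S,3R)-2-[(R)-[(tert-butyldimethylsilyl)oxy](2-ethyl-1,3-dithian-2-yl)methyl]-3-(2,2-dimethoxyethyl)-3-methylcyclopentan-1-one | O=C1CC[C@](C)(CC(OC)OC)[C@H]1[C@@H](O[Si](C)(C)C(C)(C)C)C2(CC)SCCCS2 | intermediate
18 | isopropylmagnesium chloride | CC(C)[Mg]Cl | starting material
19 | (1R,2S,3R)-2-[(R)-[(tert-butyldimethylsilyl)oxy](2-ethyl-1,3-dithian-2-yl)methyl]-3-(2,2-dimethoxyethyl)-3-methyl-1-(propan-2-yl)cyclopentan-1-ol | CC(C)[C@]1(O)CC[C@](C)(CC(OC)OC)[C@H]1[C@@H](O[Si](C)(C)C(C)(C)C)C2(CC)SCCCS2 | intermediate
20 | trimethylsilyl ether of 19 at the tertiary C4 hydroxyl | CC(C)[C@]1(O[Si](C)(C)C)CC[C@](C)(CC(OC)OC)[C@H]1[C@@H](O[Si](C)(C)C(C)(C)C)C2(CC)SCCCS2 | intermediate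
21 | (1R)-1-[(tert-butyldimethylsilyl)oxy]-1-[(1S,2R,5R)-2-(2,2-dimethoxyethyl)-2-methyl-5-(propan-2-yl)-5-[(trimethylsilyl)oxy]cyclopentyl]butan-2-one | CC(C)[C@]1(O[Si](C)(C)C)CC[C@](C)(CC(OC)OC)[C@H]1[C@@H](O[Si](C)(C)C(C)(C)C)C(=O)CC | intermediate
22 | trimethylsilyl enol ether of 21 at C7=C8 (alkene geometry not fixed) | CC(C)[C@]1(O[Si](C)(C)C)CC[C@](C)(CC(OC)OC)[C@H]1[C@@H](O[Si](C)(C)C(C)(C)C)C(O[Si](C)(C)C)=CC | intermediate
23 | (1R,4R,5S,6R)-6-[(tert-butyldimethylsilyl)oxy]-9-methoxy-1,8-dimethyl-4-(propan-2-yl)-4-[(trimethylsilyl)oxy]bicyclo[5.3.0]decan-7-one (C8 and C9 as mixture) | CC(C)[C@]1(O[Si](C)(C)C)CC[C@]2(C)CC(OC)C(C)C(=O)[C@H](O[Si](C)(C)C(C)(C)C)[C@H]21 | intermediate (not isolated)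
24 | (1R,4R,5S,6R)-6-[(tert-butyldimethylsilyl)oxy]-1,8-dimethyl-4-(propan-2-yl)-4-[(trimethylsilyl)oxy]bicyclo[5.3.0]dec-8-en-7-one | CC(C)[C@]1(O[Si](C)(C)C)CC[C@]2(C)CC=C(C)C(=O)[C@H](O[Si](C)(C)C(C)(C)C)[C@H]21 | intermediate
25 | (1R,4R,5S,6R)-4,6-dihydroxy-1,8-dimethyl-4-(propan-2-yl)bicyclo[5.3.0]dec-8-en-7-one | CC(C)[C@]1(O)CC[C@]2(C)CC=C(C)C(=O)[C@H](O)[C@H]21 | intermediate
26 | 4-(benzyloxy)benzoyl chloride | O=C(Cl)c1ccc(OCc2ccccc2)cc1 | starting material
27 | (1R,4R,5S,6R)-4-hydroxy-1,8-dimethyl-7-oxo-4-(propan-2-yl)bicyclo[5.3.0]dec-8-en-6-yl 4-(benzyloxy)benzoate | CC(C)[C@]1(O)CC[C@]2(C)CC=C(C)C(=O)[C@H](OC(=O)c3ccc(OCc4ccccc4)cc3)[C@H]21 | intermediate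
28 | (1R,4R,5S,6R,8S,9S)-4,8,9-trihydroxy-1,8-dimethyl-7-oxo-4-(propan-2-yl)bicyclo[5.3.0]decan-6-yl 4-(benzyloxy)benzoate | CC(C)[C@]1(O)CC[C@]2(C)C[C@H](O)[C@](C)(O)C(=O)[C@H](OC(=O)c3ccc(OCc4ccccc4)cc3)[C@H]21 | intermediate
29 | (1R,4R,5S,6R,8S,9S)-4,8,9-trihydroxy-1,8-dimethyl-7-oxo-4-(propan-2-yl)bicyclo[5.3.0]decan-6-yl 4-hydroxybenzoate (CNP0241001.1) | CC(C)[C@]1(O)CC[C@]2(C)C[C@H](O)[C@](C)(O)C(=O)[C@H](OC(=O)c3ccc(O)cc3)[C@H]21 | target

## Step count and risk

Total step count: 15. Longest linear sequence: 13 steps (steps 1, 2 and 5–15; the dithiane branch, steps 3, 4 and 5–15, is equally long).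

**Step 5 (key step).**
- What may go wrong: methyl transfer to the flat five-membered enone may be slow or only moderately enantioselective. The Grignard reagent may instead deprotonate C10, after which methoxide can be lost from the acetal. Facial discrimination at C5 may be weak, because the methyl group and the acetal arm on C1 differ little in size. Some syn adduct may form at C6.
- Least damaging error: the wrong configuration at C6, because C6 becomes α to the C7 ketone and can be equilibrated toward the equatorial silyloxy isomer at the stage of 24.
- Fallback: it sets out from 7 and separates the two bond formations. Conjugate methylation with AlMe3, catalysed by copper thiophene-2-carboxylate, CuO2C(C4H3S), and a chiral phosphoramidite ligand in Et2O at −30 °C, gives an aluminium enolate. This is acetylated in the flask with Ac2O to the isolable enol acetate F1. Treatment of F1 with MeLi (2 equiv, THF, 0 °C) regenerates the regiodefined lithium enolate. After exchange to magnesium with MgBr2·OEt2 (or to zinc with ZnCl2), aldehyde 13 is added at −78 °C. The sequence comes back to the route at 16. It allows the enantioselective step and the aldol step to be optimised independently and the enolate metal to be chosen for C5 and C6 selectivity.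

**Step 7.**
- What may go wrong: steric compression next to the C5 side chain may divert the reagent into enolisation toward C3, hydride transfer, or elimination of the silyloxy group. Facial selectivity may erode if the C10 arm on C1 hinders the intended face.
- Fallback: it sets out from 17 and uses a smaller sp2 nucleophile that cannot deliver hydride. Isopropenylmagnesium bromide with CeCl3 (THF, −78 °C) gives the isopropenyl carbinol F2. This is silylated with N-(trimethylsilyl)imidazole to the silyl ether F3. The dithiane is hydrolysed with MeI/CaCO3 in aqueous MeCN to the isopropenyl ethyl ketone F4. Now that sulfur is gone, the 1,1-disubstituted alkene is saturated with H2 over Pd/C in EtOAc. The sequence comes back to the route at 21.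

**Step 11.**
- What may go wrong: the C9 oxocarbenium ion may be captured by the oxygen of the C6 silyl ether (six-membered cyclic acetal with loss of silicon) or react intermolecularly, in place of the slower seven-membered closure. Acid-induced migration of the enol silane toward C6 would open a five-membered closure. The tertiary C4 silyloxy group may ionise.
- Fallback: it sets out from 22 and replaces the cationic closure by a reductive one. NBS (THF, −78 °C) converts 22 into the α-bromo ketone F5. LiBF4 in wet MeCN unmasks the acetal to the bromo keto aldehyde F6. SmI2 (THF, −78 °C, high dilution) generates the samarium enolate specifically at C8, which adds to the C9 aldehyde (intramolecular Reformatsky-type reaction) to give the β-hydroxy ketone F7. Mesylation (MsCl, Et3N) and elimination with DBU give the enone. The sequence comes back to the route at 24.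

**Step 14.**
- What may go wrong: the osmium reagent may attack the enone from the face of the C1 methyl if the ring conformation or the C6 ester shields the H5 face, giving the 8,9-bis-epimer. The electron-poor trisubstituted alkene may also react slowly and allow over-oxidation.
- Fallback: it sets out from 25 and uses the free C6 hydroxyl, which lies on the H5 face, as a hydrogen-bond donor. Stoichiometric OsO4 with TMEDA in CH2Cl2 at −78 °C should be delivered to that face. Cleavage of the osmate with aqueous NaHSO3 gives the tetraol F8. 2,2-Dimethoxypropane with pyridinium p-toluenesulfonate protects the cis C8/C9 diol as the acetonide F9. Acylation of the C6 hydroxyl with 26 (Et3N, DMAP) gives the acetonide ester F10. Aqueous AcOH at 40 °C removes the acetonide. The sequence comes back to the route at 28.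

## Further compounds

F1 | step 5 | (3R)-3-(2,2-dimethoxyethyl)-3-methylcyclopent-1-en-1-yl acetate | CC(=O)OC1=C[C@@](C)(CC(OC)OC)CC1
F2 | step 7 | isopropenyl carbinol, the analogue of 19 with prop-1-en-2-yl in place of isopropyl at C4 | C=C(C)[C@]1(O)CC[C@](C)(CC(OC)OC)[C@H]1[C@@H](O[Si](C)(C)C(C)(C)C)C2(CC)SCCCS2
F3 | step 7 | trimethylsilyl ether of F2 at the tertiary hydroxyl | C=C(C)[C@]1(O[Si](C)(C)C)CC[C@](C)(CC(OC)OC)[C@H]1[C@@H](O[Si](C)(C)C(C)(C)C)C2(CC)SCCCS2
F4 | step 7 | isopropenyl ethyl ketone, the analogue of 21 with prop-1-en-2-yl in place of isopropyl | C=C(C)[C@]1(O[Si](C)(C)C)CC[C@](C)(CC(OC)OC)[C@H]1[C@@H](O[Si](C)(C)C(C)(C)C)C(=O)CC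
F5 | step 11 | α-bromo ketone, 21 brominated at C8 (C8 as mixture) | CC(C)[C@]1(O[Si](C)(C)C)CC[C@](C)(CC(OC)OC)[C@H]1[C@@H](O[Si](C)(C)C(C)(C)C)C(=O)C(C)Br
F6 | step 11 | bromo keto aldehyde, F5 with the acetal hydrolysed to the C9 aldehyde | CC(C)[C@]1(O[Si](C)(C)C)CC[C@](C)(CC=O)[C@H]1[C@@H](O[Si](C)(C)C(C)(C)C)C(=O)C(C)Br
F7 | step 11 | (1R,4R,5S,6R)-6-[(tert-butyldimethylsilyl)oxy]-9-hydroxy-1,8-dimethyl-4-(propan-2-yl)-4-[(trimethylsilyl)oxy]bicyclo[5.3.0]decan-7-one (C8 and C9 as mixture) | CC(C)[C@]1(O[Si](C)(C)C)CC[C@]2(C)CC(O)C(C)C(=O)[C@H](O[Si](C)(C)C(C)(C)C)[C@H]21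
F8 | step 14 | (1R,4R,5S,6R,8S,9S)-4,6,8,9-tetrahydroxy-1,8-dimethyl-4-(propan-2-yl)bicyclo[5.3.0]decan-7-one | CC(C)[C@]1(O)CC[C@]2(C)C[C@H](O)[C@](C)(O)C(=O)[C@H](O)[C@H]21
F9 | step 14 | C8,C9-acetonide (isopropylidene acetal) of F8 | CC(C)[C@]1(O)CC[C@]2(C)C[C@H](OC(C)(C)O3)[C@@]3(C)C(=O)[C@H](O)[C@H]21
F10 | step 14 | C6 4-(benzyloxy)benzoate of F9 | CC(C)[C@]1(O)CC[C@]2(C)C[C@H](OC(C)(C)O3)[C@@]3(C)C(=O)[C@H](OC(=O)c4ccc(OCc5ccccc5)cc4)[C@H]21
A1 | alternative 1 | bicyclic diene methyl ester with the C4 dioxolane ketal, quaternary C1, C5=C6 and C8=C9 | COC(=O)C1=CC[C@@]2(C)CCC3(OCCO3)C2=CC1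
A2 | alternative 1 | 6-ethenyl-7-methyl-1,4-dioxaspiro[4.4]non-6-ene | C=CC1=C(C)CCC12OCCO2
A3 | alternative 1 | methyl 2-diazobut-3-enoate | C=CC(=[N+]=[N-])C(=O)OC
A4 | alternative 2 | cis-fused bicyclo[5.3.0]dec-6-ene with C1 methyl, C4 tert-butyldimethylsilyl ether and C7 triethylsilyl enol ether | CC(C)(C)[Si](C)(C)O[C@H]1CC[C@]2(C)CCCC(O[Si](CC)(CC)CC)=C[C@@H]21
A5 | alternative 2 | (3S,1E)-3-[(tert-butyldimethylsilyl)oxy]-6-methyl-1-[1-(triethylsilyloxy)cyclopropyl]hepta-1,6-diene | C=C(C)CC[C@H](O[Si](C)(C)C(C)(C)C)/C=C/C1(O[Si](CC)(CC)CC)CC1
A6 | alternative 3 | cis-fused bicyclic enedione (hydrindene with C4 and C7 ketones, C9=C10 alkene, angular methyl on C1) | O=C1CC[C@]2(C)C=CC(=O)C[C@H]12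
A7 | alternative 3 | 3-(1-methyl-4-oxocyclohexa-2,5-dien-1-yl)propanal | O=CCCC1(C)C=CC(=O)C=C1
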